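E, the limiting reagent here, is the molecule I follow through the flask, where J is charged at 2.00 equiv.

| flask | E | J | remark | time |
|---|---|---|---|---|
| delta | 0.050 M | 1.3 equiv | run made earlier |  |
| eta | 0.050 M | 3 equiv | run made earlier |  |
| alpha | 0.10 M | 2 equiv | run made earlier |  |
| flask | 0.050 M | 2.00 equiv |  | 20 min |

| run | time / min | Z / % | E / % |
|---|---|---|---|
| delta | 1.33 | 21.2 | 78.0 |
| delta | 4.00 | 45.5 | 54.7 |
| delta | 8.00 | 63.5 | 36.3 |
| delta | 12.0 | 74.5 | 25.6 |
| delta | 15.0 | 79.4 | 20.3 |
| eta | 3.00 | 67.5 | 31.6 |
| eta | 6.00 | 87.5 | 12.4 |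
| eta | 10.0 | 95.4 | 4.2 |
| eta | 12.0 | 97.1 | 1.7 |
| eta | 15.0 | 98.3 | 0.7 |
| alpha | 1.33 | 51.3 | 49.1 |
| alpha | 2.50 | 68.4 | 31.6 |
| alpha | 5.00 | 86.5 | 13.7 |
| alpha | 8.00 | 94.6 | 4.9 |
| alpha | 15.0 | 98.9 | 0.6 |

(readings scatter by 0.3 percentage points)

- Z is meant together with its L
- solid, in amounts per volume of the solution: L
- reactions considered so far: E + J -> Z; J + Z -> G; J <-> X; L <-> Z

- equivalents of J to E, everything else as given, that leave most Z at 20 min
- the amount of Z then, in percent of the E charged
- the amount of Z with the amounts as given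

The alpha run at 2.50 min gives 2.93 /M/min for the uptake constant k, the chance per minute that one E reacts, divided by c_J. The eta run at 6.00 min gives 2.90 /M/min, so I carry k across concentrations.

Two extreme flasks can be solved in the head. If c_J stayed at its charge (the pseudo-first-order picture), one E would survive 20 min with chance exp(−k c_J t), which is 0.283%. If c_J stood from the start at the excess over E, 0.0500 M, that chance would be 5.32%. Counted as J and X together, which is how k reads it, c_J falls from the first value towards the second as E reacts, so on this reckoning the chance lies between them. Integrating this charge gives 1/(2 exp(k c_E t) − 1), which is 2.73%. I therefore expect Z near 97.3%, less what goes on to G.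

The forecast says 96.7%, and 98.9% at 3.1 equiv: “At 20 min and 2.00 equiv, E left is about 2.8% and G about 0.45%, so Z ≈ 96.7%.”

The flask gives 96.5%, and 98.9% at 3.15 equiv, so the forecast stands. E is at 2.99% against my 2.73%, while X holds 0.0133 M, which k never told apart from J. A run of this same flask would show the forecast wrong if its E at 20 min stood further from the forecast's 2.8% than the scatter of 0.3 percentage points allows.

    E + J → Z (k = 0.0640 /M/s)
    J + Z → G (k = 0.00210 /M/s)
    J ⇌ X (K = 0.350, k = 0.00950 /s)
    L ⇌ Z, rate k4*(cs4 - [Z]) while solid is left; crystals form when [Z] > cs4 (solubility = 2.20 mM, k = 0.840 /s)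

Read at 8.0 min, the same flask should keep E at 18.3% by k. The computed flask has 18.8% E and 80.9% Z.

The data come from a simulation from invented constants; noise was put on by code.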